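The plan cuts the α-methylene-γ-butyrolactone through its two carbon–carbon bonds outside the acrylate unit: C6–C7 (oxygen-bearing CH to ring-fusion CH, also the last bond of the ten-membered carbocycle) and C11–C12 (α-carbon to carbonyl). One molybdenum-mediated allenic hetero-Pauson–Khand [2+2+1] reaction of an aldehyde, the inner π-bond of a terminal allene and carbon monoxide should make both, closing carbocycle and lactone and setting C6 and C7. It exploits the vicinal C6(O)/C7 pair next to the C11=C13 exo-methylene. The precursor is a 2,5-cis 2-methoxy-4-methylene-oxolane carrying the C6 aldehyde on one side and a silyloxy-substituted buta-2,3-dienyl arm on the other.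

Key step: step 14

Remarks on the chemistry (assumptions):
- Atom labels C1–C15 follow germacrane numbering of the target: C1–C10 are the ring carbons, C2 is the hemiketal carbon, the oxygen bridge runs C2–O–C5, C4=C15 and C10=C14 are the ring methylidenes, C6 is the lactone CH–O, C7 the ring-fusion CH, C8 the tigloyloxy carbon, C11 the lactone α-carbon, C12 the carbonyl and C13 the α-methylene carbon. The target is then (2S,5S,6S,7R,8S) with a trans-fused lactone.
- Acid-equilibrated ketalization at C2 is assumed to favour the anomer with the two carbon substituents of the oxolane cis (methoxy pseudo-axial); the other anomer can be re-equilibrated.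

Step 1
Reactants: 1 methyl (4R)-2,2-dimethyl-1,3-dioxolane-4-carboxylate
Product: 3 (4S)-2,2-dimethyl-4-[3-(trimethylsilyl)prop-1-en-2-yl]-1,3-dioxolane, via bis(silylmethyl) carbinol 2 (not isolated)
Conditions: Me3SiCH2MgCl (4 equiv), CeCl3, THF, −78 °C to rt; then silica gel, CH2Cl2, rt
Reagents that add atoms: (trimethylsilyl)methylmagnesium chloride, C[Si](C)(C)C[Mg]Cl
Why: Cerium-mediated double Grignard addition to the ester and Peterson elimination of the resulting β-hydroxysilane (allylsilane synthesis) should give 3; C5 comes from the chiral pool and is not touched (the descriptor changes only because the priorities change).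

Step 2
Reactants: 3 (4S)-2,2-dimethyl-4-[3-(trimethylsilyl)prop-1-en-2-yl]-1,3-dioxolane; 4 1,3-dithiane
Product: 6 2-{2-[(4S)-2,2-dimethyl-1,3-dioxolan-4-yl]prop-2-en-1-yl}-1,3-dithiane, via dithianylium tetrafluoroborate 5 (not isolated)
Conditions: 4, Ph3CBF4, CH2Cl2, reflux; then 3, CH2Cl2, −78 to −40 °C; Et3N quench
Reagents that add atoms: none
Why: Hydride abstraction from 4 gives the 1,3-dithian-2-ylium ion, which the allylsilane attacks through its CH2= terminus with loss of silicon (Hosomi–Sakurai-type SE2' allylation of a carbenium ion); the allyl shift returns the same 2-substituted allyl skeleton and installs C2 as a masked carbonyl.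

Step 3
Reactants: 7 3-(trimethylsilyl)prop-2-ynal; 8 3-chloro-2-(chloromethyl)prop-1-ene
Product: 9 rac-2-(chloromethyl)-6-(trimethylsilyl)hex-1-en-5-yn-4-ol
Conditions: Zn dust, THF/sat. aq. NH4Cl, 0 °C to rt, 8 in excess (3 equiv)
Reagents that add atoms: none
Why: Zinc-mediated Barbier allylation, in which one of the two equivalent allylic C–Cl bonds is metallated and adds 1,2 to the ynal (excess 8 limits double reaction); the carbinol centre is racemic here and is corrected in steps 4 and 5.

Step 4
Reactants: 9 rac-2-(chloromethyl)-6-(trimethylsilyl)hex-1-en-5-yn-4-ol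
Product: 10 2-(chloromethyl)-6-(trimethylsilyl)hex-1-en-5-yn-4-one
Conditions: Dess–Martin periodinane, NaHCO3, CH2Cl2, 0 °C
Reagents that add atoms: none
Why: Dess–Martin oxidation under buffered, non-basic conditions should give the ynone without moving the β,γ-double bond into conjugation.

Step 5
Reactants: 10 2-(chloromethyl)-6-(trimethylsilyl)hex-1-en-5-yn-4-one
Product: 11 (4S)-2-(chloromethyl)-6-(trimethylsilyl)hex-1-en-5-yn-4-ol
Conditions: Ru[(S,S)-TsNCHPhCHPhNH](η6-p-cymene) (1 mol %, preformed base-free amido complex), i-PrOH, rt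
Reagents that add atoms: none
Why: Noyori asymmetric transfer hydrogenation of an α,β-acetylenic ketone, in which the (S,S)-ruthenium catalyst delivers hydride to the face that gives the (S)-propargylic alcohol (alkynyl group in the place of the aryl group of the usual model); this sets C8.

Step 6
Reactants: 11 (4S)-2-(chloromethyl)-6-(trimethylsilyl)hex-1-en-5-yn-4-ol
Product: 12 tert-butyl{[(4S)-2-(chloromethyl)-6-(trimethylsilyl)hex-1-en-5-yn-4-yl]oxy}dimethylsilane
Conditions: TBSOTf, 2,6-lutidine, CH2Cl2, −78 °C
Reagents that add atoms: tert-butyldimethylsilyl trifluoromethanesulfonate, CC(C)(C)[Si](C)(C)OS(=O)(=O)C(F)(F)F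
Why: Silyl ether formation with the silyl triflate and a hindered base at low temperature protects O8 and avoids amine alkylation by the allylic chloride.

Step 7
Reactants: 6 2-{2-[(4S)-2,2-dimethyl-1,3-dioxolan-4-yl]prop-2-en-1-yl}-1,3-dithiane; 12 tert-butyl{[(4S)-2-(chloromethyl)-6-(trimethylsilyl)hex-1-en-5-yn-4-yl]oxy}dimethylsilane
Product: 14 2-{(4S)-4-[(tert-butyldimethylsilyl)oxy]-2-methylidene-6-(trimethylsilyl)hex-5-yn-1-yl}-2-{2-[(4S)-2,2-dimethyl-1,3-dioxolan-4-yl]prop-2-en-1-yl}-1,3-dithiane, via lithiated dithiane 13 (not isolated)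
Conditions: n-BuLi, THF, −30 °C; then 12, THF/HMPA, −78 to −20 °C
Reagents that add atoms: none
Why: Corey–Seebach alkylation, in which deprotonation of the 2-substituted dithiane at C2 and SN2 displacement of the primary allylic chloride (SN2' would give the same product) joins the two halves at C1–C2; no stereocentre is formed.

Step 8
Reactants: 14 the bis-allylated dithiane acetonide
Product: 15 (2S)-3-[(2-{(4S)-4-[(tert-butyldimethylsilyl)oxy]-2-methylidene-6-(trimethylsilyl)hex-5-yn-1-yl}-1,3-dithian-2-yl)methyl]but-3-ene-1,2-diol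
Conditions: 80% aq. AcOH, rt
Reagents that add atoms: none
Why: Acid hydrolysis of the terminal acetonide (acetal cleavage) frees the C5/C6 diol while the secondary silyl ether, the dithiane and the alkynylsilane should survive.

Step 9
Reactants: 15 the C5/C6 diol
Product: 16 (2S)-3-[(2-{(4S)-4-[(tert-butyldimethylsilyl)oxy]-2-methylidene-6-(trimethylsilyl)hex-5-yn-1-yl}-1,3-dithian-2-yl)methyl]-2-hydroxybut-3-en-1-yl acetate
Conditions: AcCl, 2,4,6-collidine, CH2Cl2, −78 °C
Reagents that add atoms: acetyl chloride, CC(=O)Cl
Why: Selective O-acylation of the primary hydroxyl blocks O6, so that only O5 can later close on C2 (five-membered and not six-membered ketal).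

Step 10
Reactants: 16 the primary acetate with free C5 hydroxyl
Product: 17 [(2S,5S)-5-{(4S)-4-[(tert-butyldimethylsilyl)oxy]-2-methylidene-6-(trimethylsilyl)hex-5-yn-1-yl}-5-methoxy-3-methylideneoxolan-2-yl]methyl acetate
Conditions: PhI(OCOCF3)2 (1.5 equiv), MeOH/CH2Cl2 4:1, −20 °C to rt
Reagents that add atoms: methanol, CO
Why: Oxidative dethioketalization with the hypervalent iodine reagent in methanol releases an oxocarbenium ion at C2 that is trapped by O5 and methanol to give the mixed cyclic ketal; the trifluoroacetic acid set free should equilibrate C2 to the anomer with pseudo-axial methoxy and cis carbon substituents (anomeric effect), which is the one needed.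

Step 11
Reactants: 17 the methyl ketal acetate
Product: 18 [(2S,5S)-5-{(4S)-4-[(tert-butyldimethylsilyl)oxy]-2-methylidenehex-5-yn-1-yl}-5-methoxy-3-methylideneoxolan-2-yl]methanol
Conditions: K2CO3, MeOH, rt
Reagents that add atoms: none
Why: Methanolysis (transesterification of the acetate and protodesilylation of the alkynylsilane) frees the C6 hydroxyl and the terminal alkyne in one operation; the silyl ether and the ketal are stable to carbonate.

Step 12
Reactants: 18 the terminal alkyne alcohol
Product: 20 [(2S,5S)-5-{(4S)-4-[(tert-butyldimethylsilyl)oxy]-2-methylidenehepta-5,6-dien-1-yl}-5-methoxy-3-methylideneoxolan-2-yl]methanol, via propargylic amine 19 (not isolated)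
Conditions: (CH2O)n, CuI (0.5 equiv), Cy2NH, 1,4-dioxane, reflux
Reagents that add atoms: paraformaldehyde (as formaldehyde), C=O
Why: Crabbé homologation, in which a copper-mediated Mannich reaction of the terminal alkyne is followed by intramolecular hydride transfer and loss of the imine, turns C≡CH into CH=C=CH2 (adding C13) without touching C8.

Step 13
Reactants: 20 the allenyl alcohol
Product: 21 (2S,5S)-5-{(4S)-4-[(tert-butyldimethylsilyl)oxy]-2-methylidenehepta-5,6-dien-1-yl}-5-methoxy-3-methylideneoxolane-2-carbaldehyde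
Conditions: Dess–Martin periodinane, NaHCO3, CH2Cl2, 0 °C; used at once
Reagents that add atoms: none
Why: Dess–Martin oxidation of the primary alcohol gives the α-alkoxy aldehyde under buffered conditions, and immediate use should avoid epimerization at C5 or migration of the C4 methylidene.

Step 14
Reactants: 21 the allenyl aldehyde
Product: 22 (2S,5S,6S,7S,8S)-8-[(tert-butyldimethylsilyl)oxy]-2-methoxy-2,5-epoxygermacra-4(15),10(14),11(13)-trien-12,6-olide
Conditions: Mo(CO)6 (1.2 equiv), DMSO (10 equiv), toluene (0.002 M, slow addition of 21), 100 °C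
Reagents that add atoms: molybdenum hexacarbonyl (source of carbon monoxide), [C-]#[O+].[C-]#[O+].[C-]#[O+].[C-]#[O+].[C-]#[O+].[C-]#[O+].[Mo]
Why: Proposed new method: DMSO-promoted decarbonylation of Mo(CO)6 gives a zerovalent molybdenum carbonyl that binds the C6 aldehyde and the inner C7=C11 π-bond of the allene; oxidative cyclization forms C6–C7 and an oxamolybdacycle with the metal on the central allene carbon (η3-allyl stabilised through C11=C13), CO insertion makes C11–C12, and C–O reductive elimination releases the lactone. The closest known reaction is the Mo(CO)6/DMSO-mediated (or Ru3(CO)12-catalysed) allenic hetero-Pauson–Khand cyclocarbonylation of allenyl aldehydes to α-methylene-γ-butyrolactones, so far shown only where the new carbocycle is five- or six-membered. Here the lactone is closed by the [2+2+1] carbonylative cycloaddition and the ten-membered carbocycle by the same C6–C7 coupling, exo with respect to the allene (C11=C13 stays exocyclic), as a bridging closure across the 2,5-cis-oxolane. C6 should be set by attack on the aldehyde face exposed when molybdenum is chelated by the oxolane oxygen O5 and the carbonyl oxygen (1,2-syn, Cram-chelate sense); C7 should be set by the C8 stereocentre, whose silyloxy group takes the pseudo-equatorial position of the forming ring, together with the preference of the metallacycle for a trans arrangement of the C5 and C8 substituents (trans-fused lactone). The step needs site selectivity for the inner allene π-bond with bonding at C7 and not C13 (ten- versus twelve-membered ring) and cyclization over oligomerization; the preference of molybdenum for the proximal allene π-bond, the oxolane turn that holds both chain ends on one face, and high dilution are counted on to secure this.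

Step 15
Reactants: 22 the silyl-protected tricyclic lactone
Product: 23 (2S,5S,6S,7R,8S)-8-hydroxy-2-methoxy-2,5-epoxygermacra-4(15),10(14),11(13)-trien-12,6-olide
Conditions: HF·pyridine, pyridine, THF, 0 °C to rt
Reagents that add atoms: none
Why: Fluoride-mediated silyl ether cleavage under buffered conditions frees the C8 hydroxyl and should leave the methyl ketal, the α-methylene lactone and all stereocentres untouched (the C7 descriptor changes only by priority).

Step 16
Reactants: 23 the C8 alcohol; 24 (E)-2-methylbut-2-enoyl chloride (tigloyl chloride)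
Product: 25 (2S,5S,6S,7R,8S)-2-methoxy-8-(tigloyloxy)-2,5-epoxygermacra-4(15),10(14),11(13)-trien-12,6-olide
Conditions: 24, pyridine, DMAP (cat.), CH2Cl2, 0 °C to rt
Reagents that add atoms: none
Why: DMAP-catalysed esterification of the secondary alcohol with the (E)-acid chloride installs the tiglate with retention at C8 and without E/Z isomerization, while the ketal keeps the C2 oxygen masked.

Step 17
Reactants: 25 the methyl ketal of the target
Product: 26 (2S,5S,6S,7R,8S)-2-hydroxy-8-(tigloyloxy)-2,5-epoxygermacra-4(15),10(14),11(13)-trien-12,6-olide (CNP0307443.2)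
Conditions: PPTS (cat.), acetone/H2O 4:1, rt
Reagents that add atoms: water, O
Why: Mild acid hydrolysis of the mixed ketal (acetal hydrolysis) gives the hemiketal, whose C2 configuration is fixed by the oxygen bridge of the bicycle (hydroxyl exo), so the thermodynamic product should be the target.

Compound list
1 | methyl (4R)-2,2-dimethyl-1,3-dioxolane-4-carboxylate | COC(=O)[C@H]1COC(C)(C)O1 | starting material
2 | 2-[(4R)-2,2-dimethyl-1,3-dioxolan-4-yl]-1,3-bis(trimethylsilyl)propan-2-ol | C[Si](C)(C)CC(O)(C[Si](C)(C)C)[C@H]1COC(C)(C)O1 | intermediate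
3 | (4S)-2,2-dimethyl-4-[3-(trimethylsilyl)prop-1-en-2-yl]-1,3-dioxolane | C=C(C[Si](C)(C)C)[C@H]1COC(C)(C)O1 | intermediate
4 | 1,3-dithiane | C1CSCSC1 | starting material
5 | 1,3-dithian-2-ylium tetrafluoroborate | [CH+]1SCCCS1.F[B-](F)(F)F | intermediate
6 | 2-{2-[(4S)-2,2-dimethyl-1,3-dioxolan-4-yl]prop-2-en-1-yl}-1,3-dithiane | C=C(CC1SCCCS1)[C@H]1COC(C)(C)O1 | intermediate
7 | 3-(trimethylsilyl)prop-2-ynal | C[Si](C)(C)C#CC=O | starting material
8 | 3-chloro-2-(chloromethyl)prop-1-ene | C=C(CCl)CCl | starting material
9 | rac-2-(chloromethyl)-6-(trimethylsilyl)hex-1-en-5-yn-4-ol | C=C(CCl)CC(O)C#C[Si](C)(C)C | intermediate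
10 | 2-(chloromethyl)-6-(trimethylsilyl)hex-1-en-5-yn-4-one | C=C(CCl)CC(=O)C#C[Si](C)(C)C | intermediate
11 | (4S)-2-(chloromethyl)-6-(trimethylsilyl)hex-1-en-5-yn-4-ol | C=C(CCl)C[C@H](O)C#C[Si](C)(C)C | intermediate
12 | tert-butyl{[(4S)-2-(chloromethyl)-6-(trimethylsilyl)hex-1-en-5-yn-4-yl]oxy}dimethylsilane | C=C(CCl)C[C@H](O[Si](C)(C)C(C)(C)C)C#C[Si](C)(C)C | intermediate
13 | {2-[2-((4S)-2,2-dimethyl-1,3-dioxolan-4-yl)prop-2-en-1-yl]-1,3-dithian-2-yl}lithium | [Li]C1(CC(=C)[C@H]2COC(C)(C)O2)SCCCS1 | intermediate
14 | 2-{(4S)-4-[(tert-butyldimethylsilyl)oxy]-2-methylidene-6-(trimethylsilyl)hex-5-yn-1-yl}-2-{2-[(4S)-2,2-dimethyl-1,3-dioxolan-4-yl]prop-2-en-1-yl}-1,3-dithiane | C=C(CC1(CC(=C)C[C@H](O[Si](C)(C)C(C)(C)C)C#C[Si](C)(C)C)SCCCS1)[C@H]1COC(C)(C)O1 | intermediate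
15 | (2S)-3-[(2-{(4S)-4-[(tert-butyldimethylsilyl)oxy]-2-methylidene-6-(trimethylsilyl)hex-5-yn-1-yl}-1,3-dithian-2-yl)methyl]but-3-ene-1,2-diol | C=C(CC1(CC(=C)C[C@H](O[Si](C)(C)C(C)(C)C)C#C[Si](C)(C)C)SCCCS1)[C@H](O)CO | intermediate
16 | (2S)-3-[(2-{(4S)-4-[(tert-butyldimethylsilyl)oxy]-2-methylidene-6-(trimethylsilyl)hex-5-yn-1-yl}-1,3-dithian-2-yl)methyl]-2-hydroxybut-3-en-1-yl acetate | C=C(CC1(CC(=C)C[C@H](O[Si](C)(C)C(C)(C)C)C#C[Si](C)(C)C)SCCCS1)[C@H](O)COC(C)=O | intermediate
17 | [(2S,5S)-5-{(4S)-4-[(tert-butyldimethylsilyl)oxy]-2-methylidene-6-(trimethylsilyl)hex-5-yn-1-yl}-5-methoxy-3-methylideneoxolan-2-yl]methyl acetate | C=C(C[C@H](O[Si](C)(C)C(C)(C)C)C#C[Si](C)(C)C)C[C@]1(OC)O[C@H](COC(C)=O)C(=C)C1 | intermediate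
18 | [(2S,5S)-5-{(4S)-4-[(tert-butyldimethylsilyl)oxy]-2-methylidenehex-5-yn-1-yl}-5-methoxy-3-methylideneoxolan-2-yl]methanol | C=C(C[C@H](O[Si](C)(C)C(C)(C)C)C#C)C[C@]1(OC)O[C@H](CO)C(=C)C1 | intermediate
19 | [(2S,5S)-5-{(4S)-4-[(tert-butyldimethylsilyl)oxy]-7-(dicyclohexylamino)-2-methylidenehept-5-yn-1-yl}-5-methoxy-3-methylideneoxolan-2-yl]methanol | C=C(C[C@H](O[Si](C)(C)C(C)(C)C)C#CCN(C1CCCCC1)C1CCCCC1)C[C@]1(OC)O[C@H](CO)C(=C)C1 | intermediate
20 | [(2S,5S)-5-{(4S)-4-[(tert-butyldimethylsilyl)oxy]-2-methylidenehepta-5,6-dien-1-yl}-5-methoxy-3-methylideneoxolan-2-yl]methanol | C=C(C[C@H](O[Si](C)(C)C(C)(C)C)C=C=C)C[C@]1(OC)O[C@H](CO)C(=C)C1 | intermediate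
21 | (2S,5S)-5-{(4S)-4-[(tert-butyldimethylsilyl)oxy]-2-methylidenehepta-5,6-dien-1-yl}-5-methoxy-3-methylideneoxolane-2-carbaldehyde | C=C(C[C@H](O[Si](C)(C)C(C)(C)C)C=C=C)C[C@]1(OC)O[C@H](C=O)C(=C)C1 | intermediate
22 | (2S,5S,6S,7S,8S)-8-[(tert-butyldimethylsilyl)oxy]-2-methoxy-2,5-epoxygermacra-4(15),10(14),11(13)-trien-12,6-olide | C=C1C[C@H](O[Si](C)(C)C(C)(C)C)[C@H]2C(=C)C(=O)O[C@@H]2[C@H]2O[C@@](OC)(C1)CC2=C | intermediate
23 | (2S,5S,6S,7R,8S)-8-hydroxy-2-methoxy-2,5-epoxygermacra-4(15),10(14),11(13)-trien-12,6-olide | C=C1C[C@H](O)[C@H]2C(=C)C(=O)O[C@@H]2[C@H]2O[C@@](OC)(C1)CC2=C | intermediate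
24 | (E)-2-methylbut-2-enoyl chloride (tigloyl chloride) | ClC(=O)/C(C)=C/C | starting material
25 | (2S,5S,6S,7R,8S)-2-methoxy-8-(tigloyloxy)-2,5-epoxygermacra-4(15),10(14),11(13)-trien-12,6-olide | C=C1C[C@H](OC(=O)/C(C)=C/C)[C@H]2C(=C)C(=O)O[C@@H]2[C@H]2O[C@@](OC)(C1)CC2=C | intermediate
26 | (2S,5S,6S,7R,8S)-2-hydroxy-8-(tigloyloxy)-2,5-epoxygermacra-4(15),10(14),11(13)-trien-12,6-olide (CNP0307443.2) | C=C1C[C@H](OC(=O)/C(C)=C/C)[C@H]2C(=C)C(=O)O[C@@H]2[C@H]2O[C@@](O)(C1)CC2=C | target

Total step count: 17. Longest linear sequence: 15 steps (steps 3 to 17); the left-hand fragment (steps 1 and 2) joins at step 7.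

Steps most likely to fail

1. Step 14 (the labelled step). The medium-ring oxidative cyclization may lose to oligomerization, to reaction at the outer allene π-bond or at C13, or to migration of the C4 methylidene into conjugation with the aldehyde on heating; facial selectivity at C6/C7 may also be poor. The fallback makes the two bonds one after the other with reaction types that are each known for allenes, alkenylboronates and 2-halo homoallylic alcohols. It sets out from 21: a copper-catalysed borylative allene–aldehyde cyclization (CuCl, PCy3, NaOt-Bu, B2pin2, THF, high dilution) should form C6–C7, because the 2-boryl allylcopper made by borylcupration of the allene adds to the aldehyde through its substituted terminus C7, and give the hydroxy alkenylboronate F1. Iododeboronation (NaOMe, then I2, THF, −78 °C) should give the hydroxy alkenyl iodide F2. Palladium-catalysed carbonylative lactonization (Pd(PPh3)4, CO 1 atm, Et3N, MeCN, 60 °C) then forms C11–C12 and the lactone and comes back to the route at 22. The ring size remains untested for the copper step as well.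

2. Step 10. The hypervalent iodine reagent may attack the electron-rich 1,1-disubstituted alkenes, the acid set free may move a β,γ-double bond into conjugation with the unmasked carbonyl, or the anomers may not equilibrate to the needed one. The fallback separates unmasking from ketalization and avoids an oxidant. It sets out from 16: alkylative hydrolysis of the dithiane (MeI, CaCO3, MeCN/H2O, 40 °C) should give the hydroxy ketone F3, and a separate, buffered thermodynamic ketalization (PPTS, MeOH, 3 Å molecular sieves, rt) comes back to the route at 17.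

3. Step 2. The stabilised dithianylium ion may react too slowly with the allylsilane, or the Lewis acid formed may cause protodesilylation or acetonide cleavage. The fallback reverses the polarity of the coupling. It sets out from 3: bromodesilylation (NBS, CH2Cl2, −78 °C; SE2' attack of bromine with loss of silicon) should give the allylic bromide F4, and alkylation of 2-lithio-1,3-dithiane F5 (made from 4 with n-BuLi, THF, −30 °C) with F4 at −78 °C comes back to the route at 6.

Further compounds
F1 | step 14 | ten-membered hydroxy alkenylboronate: 22 without the C12 carbonyl, with free C6–OH and a 1-(4,4,5,5-tetramethyl-1,3,2-dioxaborolan-2-yl)ethenyl group on C7 (configuration at C2, C5, C6, C7, C8 as in 22) | C=C1C[C@H](O[Si](C)(C)C(C)(C)C)[C@@H](C(=C)B3OC(C)(C)C(C)(C)O3)[C@H](O)[C@H]2O[C@@](OC)(C1)CC2=C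
F2 | step 14 | ten-membered hydroxy alkenyl iodide: as F1 with a 1-iodoethenyl group on C7 | C=C1C[C@H](O[Si](C)(C)C(C)(C)C)[C@@H](C(=C)I)[C@H](O)[C@H]2O[C@@](OC)(C1)CC2=C
F3 | step 10 | (2S,9S)-9-[(tert-butyldimethylsilyl)oxy]-2-hydroxy-3,7-dimethylidene-5-oxo-11-(trimethylsilyl)undec-10-yn-1-yl acetate | C=C(CC(=O)CC(=C)C[C@H](O[Si](C)(C)C(C)(C)C)C#C[Si](C)(C)C)[C@H](O)COC(C)=O
F4 | step 2 | (4S)-4-(3-bromoprop-1-en-2-yl)-2,2-dimethyl-1,3-dioxolane | C=C(CBr)[C@H]1COC(C)(C)O1
F5 | step 2 | 2-lithio-1,3-dithiane | [Li]C1SCCCS1
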